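The synthesis rests on the C1–C2 bond, between the benzylic carbon of the left guaiacyl ring and the methylene α to the C3 ketone. Its precursor is not a ketone but an ester: the vanillyl ester of a (5S)-5-acetoxy-3-oxoheptanoic acid, whose carboxyl group on C2 is a temporary tether. The key step exploits the free 4-OH para to the benzylic carbon and the C3 ketone: fluoride-generated phenoxide expels the β-keto carboxylate, leaving a p-quinone methide; the keto acid re-adds through C2 (never C4) and CO2 leaves. One operation forms C1–C2, erases the tether and unmasks both phenols. C5 is set earlier by a catalytic asymmetric vinylogous aldol reaction.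

Key step: step 7

Remark: heptan-3-one numbering is used throughout (C1 = benzylic CH2 of the left ring, C3 = ketone, C5 = acetoxy carbon, C7 = benzylic CH2 of the right ring); heptanoate intermediates keep the same locants for C2–C7. The stereocentre of the target is read from the SMILES as S.

Step 1
Reactants: 1 4-iodo-2-methoxyphenol
Product: 2 tert-butyl(4-iodo-2-methoxyphenoxy)dimethylsilane
Conditions: TBSCl, imidazole, DMF, rt
Reagents that add atoms: tert-butyldimethylsilyl chloride, CC(C)(C)[Si](C)(C)Cl
Why: Imidazole-assisted silylation of a phenol; the silyl ether masks the right-hand phenol so that only the secondary alcohol is acetylated in step 5, and it falls to fluoride in step 7.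

Step 2
Reactants: 2 tert-butyl(4-iodo-2-methoxyphenoxy)dimethylsilane, 3 allyl alcohol
Product: 4 3-[4-(tert-butyldimethylsilyloxy)-3-methoxyphenyl]propanal
Conditions: Pd(OAc)2 (cat.), nBu4NCl, NaHCO3, DMF, 45 °C
Reagents that add atoms: none
Why: Heck reaction under ligand-free phase-transfer conditions; the aryl group adds to the terminal alkene carbon and β-hydride elimination toward the carbinol carbon gives the enol, hence the 3-arylpropanal.

Step 3
Reactants: 5 2,2,6-trimethyl-4H-1,3-dioxin-4-one
Product: 6 [(2,2-dimethyl-6-methylidene-6H-1,3-dioxin-4-yl)oxy]trimethylsilane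
Conditions: LDA, THF, −78 °C; TMSCl, −78 °C → rt
Reagents that add atoms: chlorotrimethylsilane, C[Si](C)(C)Cl
Why: Kinetic γ-deprotonation of the vinylogous ester and O-silylation of the dienolate, the standard preparation of this silyl dienol ether.

Step 4
Reactants: 4 3-[4-(tert-butyldimethylsilyloxy)-3-methoxyphenyl]propanal, 6 [(2,2-dimethyl-6-methylidene-6H-1,3-dioxin-4-yl)oxy]trimethylsilane
Product: 8 6-[(2S)-4-[4-(tert-butyldimethylsilyloxy)-3-methoxyphenyl]-2-hydroxybutyl]-2,2-dimethyl-4H-1,3-dioxin-4-one, via silyl ether 7 (not isolated)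
Conditions: Ti(OiPr)4 / tridentate Schiff base of 2-amino-2'-hydroxy-1,1'-binaphthyl and 3-bromo-5-tert-butylsalicylaldehyde / 3,5-di-tert-butylsalicylic acid (3 mol%, antipode chosen for Re-face attack), Et2O, 0 °C; then TFA, THF–H2O, 0 °C
Reagents that add atoms: none
Why: Catalytic enantioselective vinylogous Mukaiyama aldol reaction, in which the chiral Ti(IV) Lewis acid binds the aldehyde and exposes its Re face to the γ-carbon of the dienolate, which sets C5 as S (3-arylpropanals are established substrates of this catalyst class; the sense is to be confirmed by Mosher ester analysis and the mirror-image ligand used if needed).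

Step 5
Reactants: 8 6-[(2S)-4-[4-(tert-butyldimethylsilyloxy)-3-methoxyphenyl]-2-hydroxybutyl]-2,2-dimethyl-4H-1,3-dioxin-4-one
Product: 9 (2S)-4-[4-(tert-butyldimethylsilyloxy)-3-methoxyphenyl]-1-(2,2-dimethyl-4-oxo-4H-1,3-dioxin-6-yl)butan-2-yl acetate
Conditions: Ac2O, pyridine, DMAP (cat.), CH2Cl2, 0 °C → rt
Reagents that add atoms: acetic anhydride, CC(=O)OC(C)=O
Why: DMAP-catalysed acylation of the only free hydroxyl group; the C–O bond at C5 is not touched, so the S configuration is kept, and the ester blocks lactonisation in step 6.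

Step 6
Reactants: 9 (2S)-4-[4-(tert-butyldimethylsilyloxy)-3-methoxyphenyl]-1-(2,2-dimethyl-4-oxo-4H-1,3-dioxin-6-yl)butan-2-yl acetate, 10 vanillyl alcohol (4-hydroxy-3-methoxybenzyl alcohol)
Product: 12 4-hydroxy-3-methoxybenzyl (5S)-5-acetoxy-7-[4-(tert-butyldimethylsilyloxy)-3-methoxyphenyl]-3-oxoheptanoate, via acylketene 11 (not isolated)
Conditions: 10 (1.3 equiv), toluene, 110 °C, acetone distilled off; work-up and chromatography in aprotic solvents
Reagents that add atoms: none
Why: Thermal retro-[4+2] of the dioxinone releases acetone and an acylketene, which the primary benzylic OH of 10 should capture much faster than the less nucleophilic, hydrogen-bonded guaiacol OH (acylketene trapping, i.e. acetoacetylation of an alcohol).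

Step 7
Reactants: 12 4-hydroxy-3-methoxybenzyl (5S)-5-acetoxy-7-[4-(tert-butyldimethylsilyloxy)-3-methoxyphenyl]-3-oxoheptanoate
Product: 17 (5S)-5-acetoxy-1,7-bis(4-hydroxy-3-methoxyphenyl)heptan-3-one (target), via diphenol ester 13 (not isolated), via quinone methide 14 (not isolated), via keto acid 15 (not isolated), via benzylated keto acid 16 (not isolated)
Conditions: CsF (3 equiv), DMF (0.1 M), 0 °C → rt; then AcOH, 40 °C
Reagents that add atoms: none
Why: Proposed new method: fluoride cleaves the aryl silyl ether and deprotonates the vanillyl phenol of 13, whose phenoxide expels the β-keto carboxylate by 1,6-elimination to give quinone methide 14 and keto acid 15; the enolate of 15 at C2 adds to the exocyclic methylene of 14 (1,6-addition, re-aromatising the ring) to forge C1–C2, and 16 loses CO2 on acidification. The closest known reaction types are the decarboxylative 1,6-addition of β-keto acids to p-quinone methides, the Pd-catalysed decarboxylative benzylation of benzyl β-keto esters and the fluoride- or base-triggered 1,6-elimination of 4-hydroxybenzyl esters; their combination in one tethered substrate is what is new. No ring is closed and no stereocentre is created in 17 (the transient C2 centre of 16 disappears with CO2; C5 is remote and untouched). The step needs C2 rather than C4 as the nucleophilic carbon, which the temporary carboxyl secures by making C2 the only doubly activated position, and this should also keep the C5 acetate from β-elimination because C4 is not deprotonated. It also needs C- over O-capture of 14: O-capture by carboxylate or phenoxide only regenerates a 4-hydroxybenzyl ester or ether that ionises again, whereas C-capture followed by loss of CO2 is irreversible, so the mixture should funnel to 17. Over-benzylation is disfavoured because, once the carboxyl group is lost, C2 is no longer acidic under these conditions.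

Compound list
1 | 4-iodo-2-methoxyphenol | COc1cc(I)ccc1O | starting material
2 | tert-butyl(4-iodo-2-methoxyphenoxy)dimethylsilane | COc1cc(I)ccc1O[Si](C)(C)C(C)(C)C | intermediate
3 | allyl alcohol (prop-2-en-1-ol) | C=CCO | starting material
4 | 3-[4-(tert-butyldimethylsilyloxy)-3-methoxyphenyl]propanal | COc1cc(CCC=O)ccc1O[Si](C)(C)C(C)(C)C | intermediate
5 | 2,2,6-trimethyl-4H-1,3-dioxin-4-one | CC1=CC(=O)OC(C)(C)O1 | starting material
6 | [(2,2-dimethyl-6-methylidene-6H-1,3-dioxin-4-yl)oxy]trimethylsilane | C=C1C=C(O[Si](C)(C)C)OC(C)(C)O1 | intermediate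
7 | 6-[(2S)-4-[4-(tert-butyldimethylsilyloxy)-3-methoxyphenyl]-2-(trimethylsilyloxy)butyl]-2,2-dimethyl-4H-1,3-dioxin-4-one | CC1(C)OC(C[C@H](CCc2ccc(O[Si](C)(C)C(C)(C)C)c(OC)c2)O[Si](C)(C)C)=CC(=O)O1 | intermediate
8 | 6-[(2S)-4-[4-(tert-butyldimethylsilyloxy)-3-methoxyphenyl]-2-hydroxybutyl]-2,2-dimethyl-4H-1,3-dioxin-4-one | CC1(C)OC(C[C@H](CCc2ccc(O[Si](C)(C)C(C)(C)C)c(OC)c2)O)=CC(=O)O1 | intermediate
9 | (2S)-4-[4-(tert-butyldimethylsilyloxy)-3-methoxyphenyl]-1-(2,2-dimethyl-4-oxo-4H-1,3-dioxin-6-yl)butan-2-yl acetate | CC1(C)OC(C[C@H](CCc2ccc(O[Si](C)(C)C(C)(C)C)c(OC)c2)OC(C)=O)=CC(=O)O1 | intermediate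
10 | vanillyl alcohol (4-hydroxy-3-methoxybenzyl alcohol) | COc1cc(CO)ccc1O | starting material
11 | (5S)-5-acetoxy-7-[4-(tert-butyldimethylsilyloxy)-3-methoxyphenyl]-3-oxohept-1-en-1-one (acylketene) | O=C=CC(=O)C[C@H](CCc1ccc(O[Si](C)(C)C(C)(C)C)c(OC)c1)OC(C)=O | intermediate
12 | 4-hydroxy-3-methoxybenzyl (5S)-5-acetoxy-7-[4-(tert-butyldimethylsilyloxy)-3-methoxyphenyl]-3-oxoheptanoate | COc1cc(COC(=O)CC(=O)C[C@H](CCc2ccc(O[Si](C)(C)C(C)(C)C)c(OC)c2)OC(C)=O)ccc1O | intermediate
13 | 4-hydroxy-3-methoxybenzyl (5S)-5-acetoxy-7-(4-hydroxy-3-methoxyphenyl)-3-oxoheptanoate | COc1cc(COC(=O)CC(=O)C[C@H](CCc2ccc(O)c(OC)c2)OC(C)=O)ccc1O | intermediate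
14 | 2-methoxy-4-methylidenecyclohexa-2,5-dien-1-one (p-quinone methide) | C=C1C=CC(=O)C(OC)=C1 | intermediate
15 | (5S)-5-acetoxy-7-(4-hydroxy-3-methoxyphenyl)-3-oxoheptanoic acid | OC(=O)CC(=O)C[C@H](CCc1ccc(O)c(OC)c1)OC(C)=O | intermediate
16 | (5S)-5-acetoxy-2-(4-hydroxy-3-methoxybenzyl)-7-(4-hydroxy-3-methoxyphenyl)-3-oxoheptanoic acid (C2 epimers) | COc1cc(CC(C(=O)O)C(=O)C[C@H](CCc2ccc(O)c(OC)c2)OC(C)=O)ccc1O | intermediate
17 | (5S)-5-acetoxy-1,7-bis(4-hydroxy-3-methoxyphenyl)heptan-3-one | COc1cc(CCC(=O)C[C@H](CCc2ccc(O)c(OC)c2)OC(C)=O)ccc1O | target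

Total step count: 7
Longest linear sequence: 6 (steps 1, 2, 4, 5, 6, 7)

Steps most likely to fail

Step 7 (Proposed new method). The quinone methide may be lost to self-condensation or to C-alkylation of phenoxide rings before C2 captures it. The keto carboxylate may also lose CO2 and be protonated before capture, a second benzylation may occur, or the basic medium may eliminate acetic acid across C4–C5. The fallback uses known chemistry, with alkylation and decarboxylation as separate acetoacetic ester operations; it sets out from 9 and comes back at 17. Compound 9 is heated with benzyl alcohol in toluene at 110 °C to give benzyl (5S)-5-acetoxy-7-[4-(tert-butyldimethylsilyloxy)-3-methoxyphenyl]-3-oxoheptanoate F1. F1 is alkylated at C2 with commercial 4-(benzyloxy)-3-methoxybenzyl chloride (K2CO3, cat. NaI, acetone, rt) to give benzyl (5S)-5-acetoxy-2-[4-(benzyloxy)-3-methoxybenzyl]-7-[4-(tert-butyldimethylsilyloxy)-3-methoxyphenyl]-3-oxoheptanoate F2 as C2 epimers. Hydrogenolysis (H2, Pd/C, EtOAc, then 40 °C) cleaves the benzyl ester and the benzyl ether, and the liberated β-keto acid loses CO2 to give (5S)-5-acetoxy-7-[4-(tert-butyldimethylsilyloxy)-3-methoxyphenyl]-1-(4-hydroxy-3-methoxyphenyl)heptan-3-one F3. HF·pyridine (THF, 0 °C) then removes the silyl group to give 17.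

Step 4. Facial discrimination on an unbranched aliphatic aldehyde may be insufficient, or induction may run in the opposite sense. The fallback sets the carbinol by asymmetric hydrogenation instead of an aldol reaction; it sets out from 4 and comes back at 12. Aldehyde 4 is homologated with ethyl diazoacetate and catalytic SnCl2 (Roskamp reaction) to ethyl 5-[4-(tert-butyldimethylsilyloxy)-3-methoxyphenyl]-3-oxopentanoate F4. Noyori hydrogenation with Ru–(S)-BINAP (H2, EtOH, 50 °C) should give ethyl (3S)-5-[4-(tert-butyldimethylsilyloxy)-3-methoxyphenyl]-3-hydroxypentanoate F5, following the established sense for β-keto esters. Crossed Claisen condensation with excess lithium tert-butyl acetate (THF, −78 → −30 °C) gives tert-butyl (5S)-7-[4-(tert-butyldimethylsilyloxy)-3-methoxyphenyl]-5-hydroxy-3-oxoheptanoate F6. Acetylation (Ac2O, pyridine, DMAP) gives tert-butyl (5S)-5-acetoxy-7-[4-(tert-butyldimethylsilyloxy)-3-methoxyphenyl]-3-oxoheptanoate F7. Heating F7 with 10 in toluene at 110 °C expels tert-butanol through the same acylketene 11 and gives 12.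

Step 6. The acylketene may also acylate the phenolic OH, and the free-phenol benzylic ester may ionise prematurely on heating or on silica. The fallback replaces the free phenol by a silyl-masked trigger; it sets out from 9 and comes back at 13. Commercial vanillin is silylated (TBSCl, imidazole, DMF) to 4-(tert-butyldimethylsilyloxy)-3-methoxybenzaldehyde F8 and reduced (NaBH4, MeOH, 0 °C) to 4-(tert-butyldimethylsilyloxy)-3-methoxybenzyl alcohol F9. Heating 9 with F9 in toluene at 110 °C gives 4-(tert-butyldimethylsilyloxy)-3-methoxybenzyl (5S)-5-acetoxy-7-[4-(tert-butyldimethylsilyloxy)-3-methoxyphenyl]-3-oxoheptanoate F10, which has no free phenol and should be stable to chromatography. Under the CsF conditions of step 7, F10 loses both silyl groups and gives 13 in the flask.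

Further compounds
F1 | step 7 | benzyl (5S)-5-acetoxy-7-[4-(tert-butyldimethylsilyloxy)-3-methoxyphenyl]-3-oxoheptanoate | O=C(CC(=O)C[C@H](CCc1ccc(O[Si](C)(C)C(C)(C)C)c(OC)c1)OC(C)=O)OCc1ccccc1
F2 | step 7 | benzyl (5S)-5-acetoxy-2-[4-(benzyloxy)-3-methoxybenzyl]-7-[4-(tert-butyldimethylsilyloxy)-3-methoxyphenyl]-3-oxoheptanoate (C2 epimers) | COc1cc(CC(C(=O)OCc2ccccc2)C(=O)C[C@H](CCc2ccc(O[Si](C)(C)C(C)(C)C)c(OC)c2)OC(C)=O)ccc1OCc1ccccc1
F3 | step 7 | (5S)-5-acetoxy-7-[4-(tert-butyldimethylsilyloxy)-3-methoxyphenyl]-1-(4-hydroxy-3-methoxyphenyl)heptan-3-one | COc1cc(CCC(=O)C[C@H](CCc2ccc(O[Si](C)(C)C(C)(C)C)c(OC)c2)OC(C)=O)ccc1O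
F4 | step 4 | ethyl 5-[4-(tert-butyldimethylsilyloxy)-3-methoxyphenyl]-3-oxopentanoate | CCOC(=O)CC(=O)CCc1ccc(O[Si](C)(C)C(C)(C)C)c(OC)c1
F5 | step 4 | ethyl (3S)-5-[4-(tert-butyldimethylsilyloxy)-3-methoxyphenyl]-3-hydroxypentanoate | CCOC(=O)C[C@H](CCc1ccc(O[Si](C)(C)C(C)(C)C)c(OC)c1)O
F6 | step 4 | tert-butyl (5S)-7-[4-(tert-butyldimethylsilyloxy)-3-methoxyphenyl]-5-hydroxy-3-oxoheptanoate | CC(C)(C)OC(=O)CC(=O)C[C@H](CCc1ccc(O[Si](C)(C)C(C)(C)C)c(OC)c1)O
F7 | step 4 | tert-butyl (5S)-5-acetoxy-7-[4-(tert-butyldimethylsilyloxy)-3-methoxyphenyl]-3-oxoheptanoate | CC(C)(C)OC(=O)CC(=O)C[C@H](CCc1ccc(O[Si](C)(C)C(C)(C)C)c(OC)c1)OC(C)=O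
F8 | step 6 | 4-(tert-butyldimethylsilyloxy)-3-methoxybenzaldehyde | COc1cc(C=O)ccc1O[Si](C)(C)C(C)(C)C
F9 | step 6 | 4-(tert-butyldimethylsilyloxy)-3-methoxybenzyl alcohol | COc1cc(CO)ccc1O[Si](C)(C)C(C)(C)C
F10 | step 6 | 4-(tert-butyldimethylsilyloxy)-3-methoxybenzyl (5S)-5-acetoxy-7-[4-(tert-butyldimethylsilyloxy)-3-methoxyphenyl]-3-oxoheptanoate | COc1cc(COC(=O)CC(=O)C[C@H](CCc2ccc(O[Si](C)(C)C(C)(C)C)c(OC)c2)OC(C)=O)ccc1O[Si](C)(C)C(C)(C)C
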